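**Retrosynthetic overview**

1. Locants used throughout: cycloheptane C1 (CH–O-angeloyl), C2 (CH–O of the lactone), C3 (ring-fusion CH), C4, C5 (CH2), C6 (CH–CH3), C7 (C–OH); lactone C11 (CH–CH3), C12 (C=O); side chain C8 (C=O), C9, C10 (CH–OH).
2. End game: angelate on O1 (Yamaguchi esterification), C8 ketone unmasked by ozonolysis of a C8 methylidene, silyl ethers removed.
3. Key disconnection: the C2–C3 bond, which is shared by the cycloheptane and the cis-fused γ-lactone. C2 is a carbinol carbon and C3 is β to the lactone carbonyl (a γ-hydroxy ester), so an open-chain C2 aldehyde / C3=C11 (Z)-enoate is closed by SmI2 ketyl–olefin cyclization with lactonization in the same flask (cycloheptane first, lactone second). The C7 hydroxyl, cis-1,3 to the lactone oxygen, guides it.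
4. Open chain: C7–C8 by Felkin–Anh addition of a C8–C10 alkenylcerium (from (R)-propylene oxide) to an α-silyloxy ketone; C6–C7 and the C6 methyl by (Z)-crotylboration of (S)-glyceraldehyde acetonide (C1, C2); C3, C11, C12 by B-alkyl Suzuki coupling, ozonolysis and Still–Gennari olefination.

Key step: step 14

Remark: compounds 1, 2, 7, 9, 11 (THF solution), 17 and 30 are taken as commercial.

**Route**

Step 1
Reactants: 1 (R)-propylene oxide; 2 lithium acetylide–ethylenediamine complex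
Product: 3 (R)-pent-4-yn-2-ol
Conditions: DMSO, 0 °C to rt; H2O
Reagents that add atoms: none
Why: SN2 opening of the epoxide at its unsubstituted carbon by the acetylide (epoxide alkynylation) carries the (R) centre of 1 unchanged into C10.

Step 2
Reactants: 3 (R)-pent-4-yn-2-ol
Product: 4 (R)-tert-butyldimethyl(pent-4-yn-2-yloxy)silane
Conditions: t-BuMe2SiCl, imidazole, DMF, rt
Reagents that add atoms: tert-butyldimethylsilyl chloride, CC(C)(C)[Si](C)(C)Cl
Why: Standard silyl ether formation protects the C10 hydroxyl up to the last step.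

Step 3
Reactants: 4 (R)-tert-butyldimethyl(pent-4-yn-2-yloxy)silane
Product: 6 (R)-[(4-bromopent-4-en-2-yl)oxy](tert-butyl)dimethylsilane, via bromovinylborane 5 (not isolated)
Conditions: B-bromo-9-BBN, CH2Cl2, 0 °C; then AcOH, 0 °C to rt
Reagents that add atoms: B-bromo-9-borabicyclo[3.3.1]nonane, BrB1C2CCCC1CCC2
Why: syn-Bromoboration of the terminal alkyne puts bromine on the internal carbon and protonolysis of the vinyl–boron bond with AcOH should give the 2-bromo-1-alkene (haloboration–protodeboronation).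

Step 4
Reactants: 7 methyl (S)-2,2-dimethyl-1,3-dioxolane-4-carboxylate
Product: 8 (S)-2,2-dimethyl-1,3-dioxolane-4-carbaldehyde
Conditions: i-Bu2AlH, CH2Cl2, −78 °C; MeOH, then aq. KNaC4H4O6
Reagents that add atoms: none
Why: Low-temperature partial reduction of the ester stops at the aluminium hemiacetal, which should release the configurationally intact α-alkoxy aldehyde (C1 stereocentre) on work-up.

Step 5
Reactants: 8 (S)-2,2-dimethyl-1,3-dioxolane-4-carbaldehyde; 9 (Z)-crotylboronic acid pinacol ester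
Product: 10 (1R,2S)-1-[(4S)-2,2-dimethyl-1,3-dioxolan-4-yl]-2-methylbut-3-en-1-ol
Conditions: toluene, 4 Å molecular sieves, −78 °C to rt; aq. NaHCO3
Reagents that add atoms: none
Why: Allylboration through a closed six-membered chair (Zimmerman–Traxler) transition state turns the (Z)-geometry into the syn C7-OH/C6-CH3 relationship, and the Felkin–Anh preference of (Z)-crotylboronates with this aldehyde (attack anti to the dioxolane oxygen) should set C6 as (S).

Step 6
Reactants: 10 (1R,2S)-1-[(4S)-2,2-dimethyl-1,3-dioxolan-4-yl]-2-methylbut-3-en-1-ol; 11 vinyl bromide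
Product: 13 (1R,2S)-1-[(4S)-2,2-dimethyl-1,3-dioxolan-4-yl]-2-methylhex-5-en-1-ol, via alkylborane 12 (not isolated)
Conditions: 9-BBN (2.5 equiv), THF, rt; then 11, PdCl2(dppf) (5 mol%), AsPh3, aq. K3PO4, DMF, rt
Reagents that add atoms: none
Why: Anti-Markovnikov hydroboration of the only alkene and B-alkyl Suzuki–Miyaura coupling of the primary alkylborane with vinyl bromide should extend the chain to C3 as a terminal alkene.

Step 7
Reactants: 13 (1R,2S)-1-[(4S)-2,2-dimethyl-1,3-dioxolan-4-yl]-2-methylhex-5-en-1-ol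
Product: 14 (2S)-1-[(4S)-2,2-dimethyl-1,3-dioxolan-4-yl]-2-methylhex-5-en-1-one
Conditions: Dess–Martin periodinane, NaHCO3, CH2Cl2, 0 °C to rt
Reagents that add atoms: none
Why: Buffered Dess–Martin oxidation should give the C7 ketone without epimerizing the C6 and C1 α-centres.

Step 8
Reactants: 14 (2S)-1-[(4S)-2,2-dimethyl-1,3-dioxolan-4-yl]-2-methylhex-5-en-1-one
Product: 16 (4S)-5-[(4S)-2,2-dimethyl-1,3-dioxolan-4-yl]-4-methyl-5-oxopentanal, via ozonide 15 (not isolated)
Conditions: O3, CH2Cl2, −78 °C; then PPh3, −78 °C to rt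
Reagents that add atoms: ozone, [O-][O+]=O
Why: Ozonolysis with reductive work-up cleaves the only alkene to the C3 aldehyde while ketone and acetal are inert.

Step 9
Reactants: 16 (4S)-5-[(4S)-2,2-dimethyl-1,3-dioxolan-4-yl]-4-methyl-5-oxopentanal; 17 ethyl 2-[bis(2,2,2-trifluoroethoxy)phosphoryl]propanoate
Product: 18 ethyl (2Z,6S)-7-[(4S)-2,2-dimethyl-1,3-dioxolan-4-yl]-2,6-dimethyl-7-oxohept-2-enoate
Conditions: KN(SiMe3)2, 18-crown-6, THF, −78 °C
Reagents that add atoms: none
Why: The Still–Gennari variant of the Horner–Wadsworth–Emmons reaction is aldehyde-selective and kinetically (Z)-selective, so it should give the angelate-type enoate with the ester cis to C4.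

Step 10
Reactants: 18 ethyl (2Z,6S)-7-[(4S)-2,2-dimethyl-1,3-dioxolan-4-yl]-2,6-dimethyl-7-oxohept-2-enoate
Product: 19 ethyl (2Z,6S,8S)-8,9-dihydroxy-2,6-dimethyl-7-oxonon-2-enoate
Conditions: AcOH/H2O (4:1), 40 °C
Reagents that add atoms: none
Why: Mild acetal hydrolysis frees the C1/C2 diol before any acid-sensitive allylic carbinol or silyl ether is in the molecule.

Step 11
Reactants: 19 ethyl (2Z,6S,8S)-8,9-dihydroxy-2,6-dimethyl-7-oxonon-2-enoate
Product: 20 ethyl (2Z,6S,8S)-2,6-dimethyl-7-oxo-8,9-bis(triethylsilyloxy)non-2-enoate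
Conditions: Et3SiCl (2.3 equiv), imidazole, DMF, 0 °C
Reagents that add atoms: chlorotriethylsilane, CC[Si](Cl)(CC)CC
Why: Silylation of both hydroxyls installs the non-chelating α-silyloxy group needed for step 12 and the primary triethylsilyl ether that step 13 oxidizes directly.

Step 12
Reactants: 6 (R)-[(4-bromopent-4-en-2-yl)oxy](tert-butyl)dimethylsilane; 20 ethyl (2Z,6S,8S)-2,6-dimethyl-7-oxo-8,9-bis(triethylsilyloxy)non-2-enoate
Product: 23 ethyl (2Z,6S,7R,8S)-7-hydroxy-2,6-dimethyl-7-[(4R)-4-(tert-butyldimethylsilyloxy)pent-1-en-2-yl]-8,9-bis(triethylsilyloxy)non-2-enoate, via alkenyllithium 21 (not isolated), via alkenylcerium dichloride 22 (not isolated)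
Conditions: 6, t-BuLi (2 equiv), Et2O, −78 °C; CeCl3, THF, −78 °C; then 20, −78 °C; AcOH, −78 °C
Reagents that add atoms: none
Why: Halogen–lithium exchange and transmetalation give a weakly basic alkenylcerium that should add 1,2 to the hindered ketone rather than enolize it or attack the ester, and Felkin–Anh attack anti to the C1–OSiEt3 bond (reinforced by the C6 centre) should set C7 with its oxygen trans to O1 and cis to the C6 methyl in the later ring.

Step 13
Reactants: 23 ethyl (2Z,6S,7R,8S)-7-hydroxy-2,6-dimethyl-7-[(4R)-4-(tert-butyldimethylsilyloxy)pent-1-en-2-yl]-8,9-bis(triethylsilyloxy)non-2-enoate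
Product: 24 ethyl (2Z,6S,7R,8R)-7-hydroxy-2,6-dimethyl-9-oxo-7-[(4R)-4-(tert-butyldimethylsilyloxy)pent-1-en-2-yl]-8-(triethylsilyloxy)non-2-enoate
Conditions: (COCl)2, DMSO, CH2Cl2, −78 to −40 °C; then Et3N, −78 to 0 °C
Reagents that add atoms: none
Why: Swern conditions convert a primary triethylsilyl ether directly into the aldehyde (through the alkoxysulfonium salt) while the secondary silyl ethers and the tertiary alcohol should stay untouched.

Step 14
Reactants: 24 ethyl (2Z,6S,7R,8R)-7-hydroxy-2,6-dimethyl-9-oxo-7-[(4R)-4-(tert-butyldimethylsilyloxy)pent-1-en-2-yl]-8-(triethylsilyloxy)non-2-enoate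
Product: 26 (3R,3aS,6S,7R,8S,8aR)-7-hydroxy-3,6-dimethyl-7-[(4R)-4-(tert-butyldimethylsilyloxy)pent-1-en-2-yl]-8-(triethylsilyloxy)octahydro-2H-cyclohepta[b]furan-2-one, via hydroxy ester 25 (not isolated)
Conditions: SmI2 (2.5 equiv), t-BuOH (3 equiv), THF (0.005 M), −78 °C to rt; aq. NH4Cl
Reagents that add atoms: none
Why: SmI2 reduces the aldehyde to a ketyl bound to trivalent samarium, whose carbon (C2) adds 7-exo-trig to the β-carbon (C3) of the tethered (Z)-enoate; a second SmI2 reduces the α-ester radical to a samarium enolate, t-BuOH protonates it at C11, and the C2 alkoxide closes the γ-lactone by 5-exo-trig acyl substitution with loss of ethanol. The closest known reaction type is the SmI2-mediated ketyl–olefin (aldehyde–enoate) reductive cyclization with lactonization, including its hydroxyl-directed variants and the syn preference of (Z)-enoates. The cycloheptane should close through a chair-like transition state with the three carbon substituents (C6 methyl, C7 side chain, C3 alkene) pseudo-equatorial and the three C–O bonds pseudo-axial. C2 is controlled by the C7 centre, whose free tertiary hydroxyl and the ketyl oxygen bridge one samarium in a six-membered chelate (cis-1,3 on the new ring) with the ketyl C–O antiperiplanar to the C1–OSiEt3 bond; C3 is controlled by the (Z)-geometry, which holds the ester carbonyl on the same samarium and so places C11 cis to the C2 oxygen (cis ring fusion); C11 is set by protonation of the chelated enolate from the convex face, cis to H3. The step needs cyclization to outrun simple reduction, pinacol coupling and loss of the α-silyloxy group, which high dilution, the activated acceptor, the absence of HMPA (samarium stays free to chelate) and the masking of the C8 ketone as an unactivated 1,1-disubstituted alkene should secure.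

Step 15
Reactants: 26 (3R,3aS,6S,7R,8S,8aR)-7-hydroxy-3,6-dimethyl-7-[(4R)-4-(tert-butyldimethylsilyloxy)pent-1-en-2-yl]-8-(triethylsilyloxy)octahydro-2H-cyclohepta[b]furan-2-one
Product: 28 (3R,3aS,6S,7S,8S,8aR)-7-hydroxy-3,6-dimethyl-7-[(3R)-3-(tert-butyldimethylsilyloxy)butanoyl]-8-(triethylsilyloxy)octahydro-2H-cyclohepta[b]furan-2-one, via ozonide 27 (not isolated)
Conditions: O3, CH2Cl2, −78 °C; then PPh3, −78 °C to rt
Reagents that add atoms: ozone, [O-][O+]=O
Why: Ozonolysis of the only remaining alkene, the C8 methylidene, should unmask the C8 ketone after reductive work-up.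

Step 16
Reactants: 28 (3R,3aS,6S,7S,8S,8aR)-7-hydroxy-3,6-dimethyl-7-[(3R)-3-(tert-butyldimethylsilyloxy)butanoyl]-8-(triethylsilyloxy)octahydro-2H-cyclohepta[b]furan-2-one
Product: 29 (3R,3aS,6S,7S,8S,8aR)-7,8-dihydroxy-3,6-dimethyl-7-[(3R)-3-(tert-butyldimethylsilyloxy)butanoyl]octahydro-2H-cyclohepta[b]furan-2-one
Conditions: HF·pyridine, pyridine, THF, 0 °C
Reagents that add atoms: none
Why: Buffered HF·pyridine cleaves a triethylsilyl ether much faster than a tert-butyldimethylsilyl ether (selective desilylation), so only the C1 hydroxyl should be freed.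

Step 17
Reactants: 29 (3R,3aS,6S,7S,8S,8aR)-7,8-dihydroxy-3,6-dimethyl-7-[(3R)-3-(tert-butyldimethylsilyloxy)butanoyl]octahydro-2H-cyclohepta[b]furan-2-one; 30 angelic acid
Product: 32 (3R,3aS,6S,7S,8S,8aR)-7-hydroxy-3,6-dimethyl-2-oxo-7-[(3R)-3-(tert-butyldimethylsilyloxy)butanoyl]octahydro-2H-cyclohepta[b]furan-8-yl (2Z)-2-methylbut-2-enoate, via mixed anhydride 31 (not isolated)
Conditions: 30, 2,4,6-Cl3C6H2COCl, Et3N, toluene, rt; then 29, toluene, 80 °C
Reagents that add atoms: none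
Why: Yamaguchi esterification through the mixed 2,4,6-trichlorobenzoic anhydride, run without a nucleophilic catalyst, should acylate the only secondary hydroxyl (the tertiary C7 hydroxyl does not react) and transfer the angeloyl group without (Z) to (E) isomerization.

Step 18
Reactants: 32 (3R,3aS,6S,7S,8S,8aR)-7-hydroxy-3,6-dimethyl-2-oxo-7-[(3R)-3-(tert-butyldimethylsilyloxy)butanoyl]octahydro-2H-cyclohepta[b]furan-8-yl (2Z)-2-methylbut-2-enoate
Product: 33 (3R,3aS,6S,7S,8S,8aR)-7-hydroxy-7-[(3R)-3-hydroxybutanoyl]-3,6-dimethyl-2-oxooctahydro-2H-cyclohepta[b]furan-8-yl (2Z)-2-methylbut-2-enoate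
Conditions: HF·pyridine, THF, 0 °C to rt
Reagents that add atoms: none
Why: Weakly acidic fluoride desilylation should release the C10 hydroxyl without β-elimination of the β-hydroxy ketone or isomerization of the angelate.

**Compound list**

1 | (R)-propylene oxide | C[C@@H]1CO1 | starting material
2 | lithium acetylide–ethylenediamine complex | [Li]C#C.NCCN | starting material
3 | (R)-pent-4-yn-2-ol | C[C@@H](O)CC#C | intermediate
4 | (R)-tert-butyldimethyl(pent-4-yn-2-yloxy)silane | C[C@@H](O[Si](C)(C)C(C)(C)C)CC#C | intermediate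
5 | 9-[(1Z,4R)-2-bromo-4-(tert-butyldimethylsilyloxy)pent-1-en-1-yl]-9-borabicyclo[3.3.1]nonane | C[C@@H](O[Si](C)(C)C(C)(C)C)C/C(Br)=C/B1C2CCCC1CCC2 | intermediate (not isolated)
6 | (R)-[(4-bromopent-4-en-2-yl)oxy](tert-butyl)dimethylsilane | C[C@@H](O[Si](C)(C)C(C)(C)C)CC(Br)=C | intermediate
7 | methyl (S)-2,2-dimethyl-1,3-dioxolane-4-carboxylate | CC1(C)OC[C@H](O1)C(=O)OC | starting material
8 | (S)-2,2-dimethyl-1,3-dioxolane-4-carbaldehyde | CC1(C)OC[C@H](O1)C=O | intermediate
9 | (Z)-crotylboronic acid pinacol ester | C/C=C\CB1OC(C)(C)C(C)(C)O1 | starting material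
10 | (1R,2S)-1-[(4S)-2,2-dimethyl-1,3-dioxolan-4-yl]-2-methylbut-3-en-1-ol | CC1(C)OC[C@H](O1)[C@H](O)[C@@H](C)C=C | intermediate
11 | vinyl bromide | C=CBr | starting material
12 | 9-[(3S,4R)-4-[(4S)-2,2-dimethyl-1,3-dioxolan-4-yl]-4-hydroxy-3-methylbutyl]-9-borabicyclo[3.3.1]nonane | CC1(C)OC[C@H](O1)[C@H](O)[C@@H](C)CCB1C2CCCC1CCC2 | intermediate (not isolated)
13 | (1R,2S)-1-[(4S)-2,2-dimethyl-1,3-dioxolan-4-yl]-2-methylhex-5-en-1-ol | CC1(C)OC[C@H](O1)[C@H](O)[C@@H](C)CCC=C | intermediate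
14 | (2S)-1-[(4S)-2,2-dimethyl-1,3-dioxolan-4-yl]-2-methylhex-5-en-1-one | CC1(C)OC[C@H](O1)C(=O)[C@@H](C)CCC=C | intermediate
15 | 3-[(3S)-4-[(4S)-2,2-dimethyl-1,3-dioxolan-4-yl]-3-methyl-4-oxobutyl]-1,2,4-trioxolane (ozonide of 14) | CC1(C)OC[C@H](O1)C(=O)[C@@H](C)CCC2OCOO2 | intermediate (not isolated)
16 | (4S)-5-[(4S)-2,2-dimethyl-1,3-dioxolan-4-yl]-4-methyl-5-oxopentanal | CC1(C)OC[C@H](O1)C(=O)[C@@H](C)CCC=O | intermediate
17 | ethyl 2-[bis(2,2,2-trifluoroethoxy)phosphoryl]propanoate | CCOC(=O)C(C)P(=O)(OCC(F)(F)F)OCC(F)(F)F | starting material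
18 | ethyl (2Z,6S)-7-[(4S)-2,2-dimethyl-1,3-dioxolan-4-yl]-2,6-dimethyl-7-oxohept-2-enoate | CC1(C)OC[C@H](O1)C(=O)[C@@H](C)CC/C=C(/C)C(=O)OCC | intermediate
19 | ethyl (2Z,6S,8S)-8,9-dihydroxy-2,6-dimethyl-7-oxonon-2-enoate | OC[C@H](O)C(=O)[C@@H](C)CC/C=C(/C)C(=O)OCC | intermediate
20 | ethyl (2Z,6S,8S)-2,6-dimethyl-7-oxo-8,9-bis(triethylsilyloxy)non-2-enoate | CC[Si](CC)(CC)OC[C@H](O[Si](CC)(CC)CC)C(=O)[C@@H](C)CC/C=C(/C)C(=O)OCC | intermediate
21 | [(4R)-4-(tert-butyldimethylsilyloxy)pent-1-en-2-yl]lithium | C[C@@H](O[Si](C)(C)C(C)(C)C)CC([Li])=C | intermediate (not isolated)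
22 | dichloro[(4R)-4-(tert-butyldimethylsilyloxy)pent-1-en-2-yl]cerium | C[C@@H](O[Si](C)(C)C(C)(C)C)CC(=C)[Ce](Cl)Cl | intermediate (not isolated)
23 | ethyl (2Z,6S,7R,8S)-7-hydroxy-2,6-dimethyl-7-[(4R)-4-(tert-butyldimethylsilyloxy)pent-1-en-2-yl]-8,9-bis(triethylsilyloxy)non-2-enoate | CC[Si](CC)(CC)OC[C@H](O[Si](CC)(CC)CC)[C@](O)(C(=C)C[C@@H](C)O[Si](C)(C)C(C)(C)C)[C@@H](C)CC/C=C(/C)C(=O)OCC | intermediate
24 | ethyl (2Z,6S,7R,8R)-7-hydroxy-2,6-dimethyl-9-oxo-7-[(4R)-4-(tert-butyldimethylsilyloxy)pent-1-en-2-yl]-8-(triethylsilyloxy)non-2-enoate | O=C[C@H](O[Si](CC)(CC)CC)[C@](O)(C(=C)C[C@@H](C)O[Si](C)(C)C(C)(C)C)[C@@H](C)CC/C=C(/C)C(=O)OCC | intermediate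
25 | γ-hydroxy ethyl ester, the open form of lactone 26 (C2 hydroxyl free, ethyl propanoate on C3; configuration at C1, C2, C3, C6, C7, C10, C11 as in 26) | CC[Si](CC)(CC)O[C@H]1[C@H](O)[C@@H](CC[C@H](C)[C@@]1(O)C(=C)C[C@@H](C)O[Si](C)(C)C(C)(C)C)[C@@H](C)C(=O)OCC | intermediate (not isolated)
26 | (3R,3aS,6S,7R,8S,8aR)-7-hydroxy-3,6-dimethyl-7-[(4R)-4-(tert-butyldimethylsilyloxy)pent-1-en-2-yl]-8-(triethylsilyloxy)octahydro-2H-cyclohepta[b]furan-2-one | CC[Si](CC)(CC)O[C@H]1[C@@H]2OC(=O)[C@H](C)[C@@H]2CC[C@H](C)[C@@]1(O)C(=C)C[C@@H](C)O[Si](C)(C)C(C)(C)C | intermediate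
27 | ozonide of 26 (1,2,4-trioxolane at C8) | CC[Si](CC)(CC)O[C@H]1[C@@H]2OC(=O)[C@H](C)[C@@H]2CC[C@H](C)[C@@]1(O)C3(OCOO3)C[C@@H](C)O[Si](C)(C)C(C)(C)C | intermediate (not isolated)
28 | (3R,3aS,6S,7S,8S,8aR)-7-hydroxy-3,6-dimethyl-7-[(3R)-3-(tert-butyldimethylsilyloxy)butanoyl]-8-(triethylsilyloxy)octahydro-2H-cyclohepta[b]furan-2-one | CC[Si](CC)(CC)O[C@H]1[C@@H]2OC(=O)[C@H](C)[C@@H]2CC[C@H](C)[C@@]1(O)C(=O)C[C@@H](C)O[Si](C)(C)C(C)(C)C | intermediate
29 | (3R,3aS,6S,7S,8S,8aR)-7,8-dihydroxy-3,6-dimethyl-7-[(3R)-3-(tert-butyldimethylsilyloxy)butanoyl]octahydro-2H-cyclohepta[b]furan-2-one | O[C@H]1[C@@H]2OC(=O)[C@H](C)[C@@H]2CC[C@H](C)[C@@]1(O)C(=O)C[C@@H](C)O[Si](C)(C)C(C)(C)C | intermediate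
30 | angelic acid, (2Z)-2-methylbut-2-enoic acid | C/C=C(/C)C(=O)O | starting material
31 | (2Z)-2-methylbut-2-enoic 2,4,6-trichlorobenzoic anhydride | C/C=C(/C)C(=O)OC(=O)c1c(Cl)cc(Cl)cc1Cl | intermediate (not isolated)
32 | (3R,3aS,6S,7S,8S,8aR)-7-hydroxy-3,6-dimethyl-2-oxo-7-[(3R)-3-(tert-butyldimethylsilyloxy)butanoyl]octahydro-2H-cyclohepta[b]furan-8-yl (2Z)-2-methylbut-2-enoate | C/C=C(/C)C(=O)O[C@H]1[C@@H]2OC(=O)[C@H](C)[C@@H]2CC[C@H](C)[C@@]1(O)C(=O)C[C@@H](C)O[Si](C)(C)C(C)(C)C | intermediate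
33 | (3R,3aS,6S,7S,8S,8aR)-7-hydroxy-7-[(3R)-3-hydroxybutanoyl]-3,6-dimethyl-2-oxooctahydro-2H-cyclohepta[b]furan-8-yl (2Z)-2-methylbut-2-enoate | C/C=C(/C)C(=O)O[C@H]1[C@@H]2OC(=O)[C@H](C)[C@@H]2CC[C@H](C)[C@@]1(O)C(=O)C[C@@H](C)O | target

**Step count and risks**

Total step count: 18. Longest linear sequence: 15 steps (steps 4 to 18, from 7); the side-chain branch (steps 1 to 3) joins at step 12.

Steps most likely to fail:

1. Step 14 (key step). Protonation of the samarium enolate may not discriminate the two faces at C11 if the ester is not held on samarium, so part of the material would lactonize as the C11 epimer. The fallback sets out from 24. The cyclization is run as in step 14 and the crude lactones, 26 together with the 11-epi lactone F1, are not separated. They are treated with LiN(i-Pr)2 (2.2 equiv, THF, −78 °C) to form one dianion (C7 alkoxide and lactone enolate), which is quenched at −78 °C with 2,6-di-tert-butylphenol. Kinetic protonation of the planar cis-fused lactone enolate from its convex face should funnel both epimers into 26, where the route is rejoined.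

2. Step 12. Facial selectivity of the 1,2-addition may be eroded by chelation of the metal between the carbonyl and the α-silyloxy oxygen, and the new tertiary alkoxide may trigger silyl migration from O1. The fallback sets out from 18 (with reagent 22 generated from 6 as in step 12) and returns at 23. Addition of 22 to the dioxolane ketone 18 (THF, −78 °C) should give the tertiary alcohol acetonide F2; here the Felkin–Anh model and chelation by the ring β-oxygen predict the same face, and no silyl group is present to migrate. Acetal hydrolysis (AcOH/H2O, rt) gives the triol F3, and silylation of its primary and secondary hydroxyls (Et3SiCl, imidazole, DMF, 0 °C) arrives at 23.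

3. Step 17. Acylation of the hindered C1 hydroxyl may be slow, and prolonged heating may isomerize the angeloyl donor to the (E) (tigloyl) isomer. The fallback sets out from 29 and returns at 32. Acylation of 29 with 2-[bis(2,2,2-trifluoroethoxy)phosphoryl]propanoic acid (EDC, DMAP, CH2Cl2) gives the phosphonoester F4. Still–Gennari olefination of F4 with acetaldehyde (KN(SiMe3)2, 18-crown-6, THF, −78 °C) then builds the (Z)-2-methylbut-2-enoate in place.

**Further compounds**

F1 | step 14 | (3S,3aS,6S,7R,8S,8aR)-7-hydroxy-3,6-dimethyl-7-[(4R)-4-(tert-butyldimethylsilyloxy)pent-1-en-2-yl]-8-(triethylsilyloxy)octahydro-2H-cyclohepta[b]furan-2-one (11-epi lactone) | CC[Si](CC)(CC)O[C@H]1[C@@H]2OC(=O)[C@@H](C)[C@@H]2CC[C@H](C)[C@@]1(O)C(=C)C[C@@H](C)O[Si](C)(C)C(C)(C)C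
F2 | step 12 | ethyl (2Z,6S,7R)-7-[(4S)-2,2-dimethyl-1,3-dioxolan-4-yl]-7-hydroxy-2,6-dimethyl-7-[(4R)-4-(tert-butyldimethylsilyloxy)pent-1-en-2-yl]hept-2-enoate | CC1(C)OC[C@H](O1)[C@](O)(C(=C)C[C@@H](C)O[Si](C)(C)C(C)(C)C)[C@@H](C)CC/C=C(/C)C(=O)OCC
F3 | step 12 | ethyl (2Z,6S,7R,8S)-7,8,9-trihydroxy-2,6-dimethyl-7-[(4R)-4-(tert-butyldimethylsilyloxy)pent-1-en-2-yl]non-2-enoate | OC[C@H](O)[C@](O)(C(=C)C[C@@H](C)O[Si](C)(C)C(C)(C)C)[C@@H](C)CC/C=C(/C)C(=O)OCC
F4 | step 17 | (3R,3aS,6S,7S,8S,8aR)-7-hydroxy-3,6-dimethyl-2-oxo-7-[(3R)-3-(tert-butyldimethylsilyloxy)butanoyl]octahydro-2H-cyclohepta[b]furan-8-yl 2-[bis(2,2,2-trifluoroethoxy)phosphoryl]propanoate | CC(C(=O)O[C@H]1[C@@H]2OC(=O)[C@H](C)[C@@H]2CC[C@H](C)[C@@]1(O)C(=O)C[C@@H](C)O[Si](C)(C)C(C)(C)C)P(=O)(OCC(F)(F)F)OCC(F)(F)F
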